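Choosing the nucleophile charge starts from the test of one nucleophile per electrophile.

    electrophile + nucleophile → acid set free + target (k1 = 43 M⁻¹ min⁻¹)
    nucleophile + acid set free ⇌ protonated nucleophile, settled at all times (K2 = 2400 M⁻¹)
    nucleophile + target → over-reaction product (k3 = 0.64 M⁻¹ min⁻¹)
    electrophile + protic impurity → quenched substrate (k4 = 14 M⁻¹ min⁻¹)

electrophile 0.10 M; protic impurity 2.00 mM; time 10 min

* the concentration of nucleophile at which the part of the electrophile that has reacted at 10 min is just 90%, in M

1. One equivalent would serve if a nucleophile molecule at the fork between staying free and taking up acid mostly stayed free, so the equilibrium constant 2400 M⁻¹ times c(acid set free) would have to lie below one. Unbound acid at the level of the charged electrophile gives odds of 240, far above that limit, so this flask stands a long way off and each coupling tends to cost a second nucleophile.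

2. My own reckoning lets the impurity take its whole charge, which leaves 0.0880 M to couple and, at two nucleophiles per coupling, a bill of 0.176 M.

3. That bill leaves out the coupling that creeps on after acid outruns nucleophile, through the small amount of free nucleophile the balance keeps. Free nucleophile is then c(protonated nucleophile)/(2400 M⁻¹·s), with s the unbound acid, so the creep constant, the coupling constant over the equilibrium constant, is κ = 43 M⁻¹ min⁻¹/2400 M⁻¹ = 0.0179 min⁻¹. Holding electrophile left, u, and protonated nucleophile, y, steady gives s = 2√(κ·t·u·y).

4. With u = 0.0100 M and y = 0.0880 M, s is 0.0251 M. Taking that from y gives s = 0.0212 M, so the estimated charge, the bill less s, is 0.155 M.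

5. The forecast says 0.15 M, since “the equilibrium is not so tight that free nucleophile vanishes”. My figure is slightly higher.

The simulation gives 0.156 M. By 1.00 min this flask has used 76.4% of its electrophile, and the rest of the 10 min carries it to the level asked. The flask with half the nucleophile, 0.0780 M, ends at 55.6%, which by balance, with the impurity's whole charge taken and over-reaction left aside, means about 0.0536 M coupled and s = 0.0292 M. The creep constant with that flask's u and y gives s = 0.0279 M.

(The rate constants were set for the occasion; what happens was integrated by code.)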